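**Plan**

1. Retrosynthesis: first the two O-benzyl bonds on ring A are cut; then ring B is cut at C1'–C6'. Ring B is a symmetric 5-substituted 2-methoxyresorcinol (O on C3', C4', C5'), so its six carbons map onto a 4-methoxyhexane-1,3,5-trione whose C1 carbonyl sits on C2 of the chromone.
2. Next the chain is cut between C1 and C2 of the trione (chromone-2-carboxylate plus 3-methoxypentane-2,4-dione), then ring C at O1–C2 and C2–C3 (o-hydroxyacetophenone plus diethyl oxalate), then the two C–OMe bonds of ring A.
3. Forward: ring A is dressed on 2,4,6-trihydroxyacetophenone (benzylation, dibromination, double methoxylation), and ring C is closed onto it with diethyl oxalate.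
4. The chain is then joined by acylation of a diketone dianion, ring B closes last by aldol aromatization, and hydrogenolysis ends the route.
5. Stereochemistry: the target has no stereocentre and no stereogenic double bond; the sp3 centres that appear in 12 and 13 are labile and vanish on aromatization.

Key step: step 8

Remark: 1,3-dicarbonyl compounds (6, 10, 12, 13) are drawn as keto tautomers although they should be largely enolized; primed locants refer to ring B in flavone numbering.

**Route**

Step 1
Reactants: 1 2,4,6-trihydroxyacetophenone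
Product: 2 1-[2,4-bis(benzyloxy)-6-hydroxyphenyl]ethan-1-one
Conditions: BnBr (2.1 equiv), K2CO3 (2.2 equiv), DMF, 0 °C → rt
Reagents that add atoms: benzyl bromide, BrCc1ccccc1
Why: Williamson etherification should alkylate the 4-hydroxyl and one ortho hydroxyl, while the second ortho hydroxyl stays hydrogen-bonded to the acetyl carbonyl and is left free, as is usual for phloroacetophenone.

Step 2
Reactants: 2 1-[2,4-bis(benzyloxy)-6-hydroxyphenyl]ethan-1-one
Product: 3 1-[2,4-bis(benzyloxy)-3,5-dibromo-6-hydroxyphenyl]ethan-1-one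
Conditions: NBS (2.1 equiv), DMF, 0 °C → rt, dark
Reagents that add atoms: N-bromosuccinimide, O=C1CCC(=O)N1Br
Why: Electrophilic aromatic bromination in a polar solvent should take the only two free ring positions, each flanked by two oxygen substituents, well before the acetyl methyl group or the benzyl rings react.

Step 3
Reactants: 3 1-[2,4-bis(benzyloxy)-3,5-dibromo-6-hydroxyphenyl]ethan-1-one
Product: 4 1-[2,4-bis(benzyloxy)-6-hydroxy-3,5-dimethoxyphenyl]ethan-1-one
Conditions: NaOMe (25% in MeOH, 10 equiv), CuBr (0.5 equiv), DMF, 110 °C, Ar; then 1 M HCl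
Reagents that add atoms: sodium methoxide, [Na+].[O-]C
Why: Ullmann-type copper-mediated methoxylation of aryl bromides with NaOMe in DMF is established for bromophenols, bromo-hydroxyacetophenones and 6,8-dibromo-5,7-dihydroxyflavones, and the phenoxide formed in the flask keeps the ketone from condensing.

Step 4
Reactants: 4 1-[2,4-bis(benzyloxy)-6-hydroxy-3,5-dimethoxyphenyl]ethan-1-one; 5 diethyl oxalate
Product: 7 ethyl 5,7-bis(benzyloxy)-6,8-dimethoxy-4-oxo-4H-chromene-2-carboxylate, via diketo ester 6 (not isolated)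
Conditions: (a) NaOEt (4 equiv), 5 (3 equiv), EtOH–THF, 65 °C; (b) HCl in EtOH, 60 °C
Reagents that add atoms: none
Why: Crossed Claisen condensation of the methyl ketone enolate with non-enolizable diethyl oxalate gives the 2,4-dioxobutanoate, whose phenol adds to the 2-keto group and loses water under acid (the classical chromone-2-carboxylate synthesis); dilute ethanolic HCl is chosen so that the acid-sensitive 5-benzyl ether should survive.

Step 5
Reactants: 8 pentane-2,4-dione
Product: 9 3-diazopentane-2,4-dione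
Conditions: 4-acetamidobenzenesulfonyl azide (1.05 equiv), Et3N, MeCN, 0 °C → rt
Reagents that add atoms: 4-acetamidobenzenesulfonyl azide, CC(=O)Nc1ccc(cc1)S(=O)(=O)N=[N+]=[N-]
Why: Regitz diazo transfer from a sulfonyl azide to the amine-generated enolate of a 1,3-diketone is the standard route to 2-diazo-1,3-diketones.

Step 6
Reactants: 9 3-diazopentane-2,4-dione
Product: 10 3-methoxypentane-2,4-dione
Conditions: Rh2(OAc)4 (1 mol %), MeOH (5 equiv), 1,2-dichloroethane, 70 °C, slow addition of 9
Reagents that add atoms: methanol, CO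
Why: The rhodium carbenoid formed from the diazo diketone and dirhodium tetraacetate inserts into the O–H bond of methanol through an oxonium ylide and proton shift, a standard carbenoid O–H insertion.

Step 7
Reactants: 7 ethyl 5,7-bis(benzyloxy)-6,8-dimethoxy-4-oxo-4H-chromene-2-carboxylate; 10 3-methoxypentane-2,4-dione
Product: 12 1-[5,7-bis(benzyloxy)-6,8-dimethoxy-4-oxo-4H-chromen-2-yl]-4-methoxyhexane-1,3,5-trione, via dilithio diketone 11 (not isolated)
Conditions: 10 (2.2 equiv), LiN(CHMe2)2 (LDA, 4.5 equiv), THF, −78 → 0 °C; then 7, −78 → −30 °C; AcOH, −78 °C, pH 5 buffer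
Reagents that add atoms: none
Why: This is the Claisen-type γ-acylation of a β-diketone dianion by an ester: the terminal carbanion of 11 is its most nucleophilic site and attacks the ester carbonyl, and the triketone is held as its enolate (hence two equivalents of 11) until the cold, weakly acidic quench.

Step 8
Reactants: 12 1-[5,7-bis(benzyloxy)-6,8-dimethoxy-4-oxo-4H-chromen-2-yl]-4-methoxyhexane-1,3,5-trione
Product: 14 5,7-bis(benzyloxy)-2-(3,5-dihydroxy-4-methoxyphenyl)-6,8-dimethoxy-4H-chromen-4-one, via cyclic aldol adduct 13 (not isolated)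
Conditions: DBU (3 equiv), dry MeCN, 0 → 50 °C, Ar; then AcOH
Reagents that add atoms: none
Why: DBU deprotonates the polyketone reversibly, and the small equilibrium share of enolate at the terminal methyl carbon (chain C6) adds to the ketone on chromone C2 (chain C1), the most electrophilic carbonyl of the chain because it bears the electron-poor heteroaryl group, forming C1'–C6'; E1cB loss of hydroxide from 13 and enolization of the two remaining ketones then give the 2-methoxyresorcinol irreversibly. The closest known reaction type is the base-mediated intramolecular aldol condensation and aromatization of 1-aryl-1,3,5-triketones with a terminal methyl group to 5-arylresorcinols, the chemistry that turns heptane-2,4,6-trione into orcinol. Ring B closes in a 6-(enolendo)-exo-trig mode, the only six-membered carbocyclic aldol the chain allows, since every other carbon–carbon closure would give a four-membered ring. No stereocentre is set: the carbinol and methoxy-bearing centres of 13 are destroyed by aromatization. The step needs carbon rather than oxygen cyclization and an intact pyranone: acid-free basic conditions disfavour dehydration of the hemiketal that leads to a 4-pyranone, and an anhydrous, hindered amidine base avoids the attack at C2 of the 2-acylchromone that hydroxide or alkoxide would make. Aromatization is the thermodynamic sink that should draw the reversible pre-equilibria (enolate isomers, hemiketal) toward 14.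

Step 9
Reactants: 14 5,7-bis(benzyloxy)-2-(3,5-dihydroxy-4-methoxyphenyl)-6,8-dimethoxy-4H-chromen-4-one
Product: 15 2-(3,5-dihydroxy-4-methoxyphenyl)-5,7-dihydroxy-6,8-dimethoxy-4H-chromen-4-one
Conditions: H2 (1 atm), 10% Pd/C, EtOAc–MeOH, rt
Reagents that add atoms: none
Why: Catalytic hydrogenolysis of aryl benzyl ethers over palladium on carbon at atmospheric pressure should free the 5- and 7-hydroxyls without reducing the pyranone double bond or touching the methyl ethers.

**Compound list**

1 | 2,4,6-trihydroxyacetophenone (1-(2,4,6-trihydroxyphenyl)ethan-1-one) | CC(=O)c1c(O)cc(O)cc1O | starting material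
2 | 1-[2,4-bis(benzyloxy)-6-hydroxyphenyl]ethan-1-one | CC(=O)c1c(O)cc(OCc2ccccc2)cc1OCc1ccccc1 | intermediate
3 | 1-[2,4-bis(benzyloxy)-3,5-dibromo-6-hydroxyphenyl]ethan-1-one | CC(=O)c1c(O)c(Br)c(OCc2ccccc2)c(Br)c1OCc1ccccc1 | intermediate
4 | 1-[2,4-bis(benzyloxy)-6-hydroxy-3,5-dimethoxyphenyl]ethan-1-one | CC(=O)c1c(O)c(OC)c(OCc2ccccc2)c(OC)c1OCc1ccccc1 | intermediate
5 | diethyl oxalate | CCOC(=O)C(=O)OCC | starting material
6 | ethyl 4-[2,4-bis(benzyloxy)-6-hydroxy-3,5-dimethoxyphenyl]-2,4-dioxobutanoate (not isolated) | CCOC(=O)C(=O)CC(=O)c1c(O)c(OC)c(OCc2ccccc2)c(OC)c1OCc1ccccc1 | intermediate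
7 | ethyl 5,7-bis(benzyloxy)-6,8-dimethoxy-4-oxo-4H-chromene-2-carboxylate | CCOC(=O)c1cc(=O)c2c(OCc3ccccc3)c(OC)c(OCc3ccccc3)c(OC)c2o1 | intermediate
8 | pentane-2,4-dione | CC(=O)CC(C)=O | starting material
9 | 3-diazopentane-2,4-dione | CC(=O)C(=[N+]=[N-])C(C)=O | intermediate
10 | 3-methoxypentane-2,4-dione | CC(=O)C(OC)C(C)=O | intermediate
11 | dilithium dianion of 3-methoxypentane-2,4-dione, lithiated at C1 and on the enolate oxygen (not isolated; enolate geometry not defined) | [Li]CC(=O)C(OC)=C(C)O[Li] | intermediate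
12 | 1-[5,7-bis(benzyloxy)-6,8-dimethoxy-4-oxo-4H-chromen-2-yl]-4-methoxyhexane-1,3,5-trione (C4 of the chain labile, racemic) | COc1c(OCc2ccccc2)c2c(=O)cc(C(=O)CC(=O)C(OC)C(C)=O)oc2c(OC)c1OCc1ccccc1 | intermediate
13 | 5,7-bis(benzyloxy)-2-(1-hydroxy-4-methoxy-3,5-dioxocyclohexyl)-6,8-dimethoxy-4H-chromen-4-one (not isolated; cis/trans mixture, of no consequence) | COC1C(=O)CC(O)(CC1=O)c1cc(=O)c2c(OCc3ccccc3)c(OC)c(OCc3ccccc3)c(OC)c2o1 | intermediate
14 | 5,7-bis(benzyloxy)-2-(3,5-dihydroxy-4-methoxyphenyl)-6,8-dimethoxy-4H-chromen-4-one | COc1c(OCc2ccccc2)c2c(=O)cc(-c3cc(O)c(OC)c(O)c3)oc2c(OC)c1OCc1ccccc1 | intermediate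
15 | 2-(3,5-dihydroxy-4-methoxyphenyl)-5,7-dihydroxy-6,8-dimethoxy-4H-chromen-4-one | COc1c(O)cc(-c2cc(=O)c3c(O)c(OC)c(O)c(OC)c3o2)cc1O | target

**Step count**

Total steps: 9. Longest linear sequence: 7 steps (1, 2, 3, 4, 7, 8, 9) from 2,4,6-trihydroxyacetophenone; steps 5 and 6 form the side branch.

**Steps most likely to fail**

Step 8. The enolization toward the terminal methyl group may be too slow, so that base opening of the pyranone at C2 or oxygen cyclization of the chain to a 4-pyranone runs ahead of the carbon–carbon closure.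
The fallback brings ring B in preformed and closes ring C last. It sets out from compound 4 and comes back at compound 15.
- Commercial 3,5-dihydroxy-4-methoxybenzoic acid would be perbenzylated (BnBr, K2CO3, DMF) to benzyl 3,5-bis(benzyloxy)-4-methoxybenzoate F1.
- Saponification (NaOH, MeOH–THF–H2O) would give 3,5-bis(benzyloxy)-4-methoxybenzoic acid F2.
- Steglich esterification of phenol 4 with F2 (EDC·HCl, DMAP, CH2Cl2) would give 2-acetyl-3,5-bis(benzyloxy)-4,6-dimethoxyphenyl 3,5-bis(benzyloxy)-4-methoxybenzoate F3.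
- Baker–Venkataraman rearrangement (lithium hexamethyldisilazide, THF, −78 °C → rt) would give 1-[2,4-bis(benzyloxy)-6-hydroxy-3,5-dimethoxyphenyl]-3-[3,5-bis(benzyloxy)-4-methoxyphenyl]propane-1,3-dione F4.
- Cyclodehydration (cat. H2SO4, AcOH, 60 °C) would give 5,7-bis(benzyloxy)-2-[3,5-bis(benzyloxy)-4-methoxyphenyl]-6,8-dimethoxy-4H-chromen-4-one F5.
- Hydrogenolysis of all four benzyl ethers (H2, 10% Pd/C) would give 15.

Step 7. The hard dianion may add in conjugate fashion to C2 of the pyranone, or to the C4 carbonyl, instead of attacking the ester, and excess dianion may degrade the product enolate.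
The fallback replaces the carbanion by a neutral silyl dienol ether in a Mukaiyama-type γ-acylation. It sets out from compounds 7 and 10 and comes back at compound 12.
- Ester 7 would be saponified (LiOH, THF–H2O, 0 °C) to 5,7-bis(benzyloxy)-6,8-dimethoxy-4-oxo-4H-chromene-2-carboxylic acid F6.
- Oxalyl chloride and catalytic DMF in CH2Cl2 would convert F6 into 5,7-bis(benzyloxy)-6,8-dimethoxy-4-oxo-4H-chromene-2-carbonyl chloride F7.
- Diketone 10 would be silylated twice (Me3SiOTf, Et3N, Et2O, 0 °C) to 3-methoxy-2,4-bis(trimethylsilyloxy)penta-1,3-diene F8.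
- F7 and F8 (CH2Cl2, −78 °C → rt) should couple at the terminal carbon of the diene to give 1-[5,7-bis(benzyloxy)-6,8-dimethoxy-4-oxo-4H-chromen-2-yl]-4-methoxy-5-(trimethylsilyloxy)hex-4-ene-1,3-dione F9.
- Aqueous work-up would desilylate F9 to 12.

Step 3. Substitution at the bromide shielded by two benzyloxy groups may be sluggish, so that reductive loss of bromine competes and mono-methoxylated material accumulates.
The fallback makes the hindered C–O bond by electrophilic oxidation para to the phenoxide and keeps copper chemistry only for the easy position next to the phenol. It sets out from compound 2 and comes back at compound 4.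
- Elbs persulfate oxidation of 2 (K2S2O8, aqueous NaOH–pyridine, rt) would give potassium 3-acetyl-2,6-bis(benzyloxy)-4-hydroxyphenyl sulfate F10.
- Hydrolysis with warm dilute HCl would give 1-[2,4-bis(benzyloxy)-3,6-dihydroxyphenyl]ethan-1-one F11.
- Methylation of the non-chelated hydroxyl (Me2SO4, 1.05 equiv, K2CO3, acetone) would give 1-[2,4-bis(benzyloxy)-6-hydroxy-3-methoxyphenyl]ethan-1-one F12.
- Bromination at the one remaining ring position (NBS, DMF) would give 1-[2,4-bis(benzyloxy)-5-bromo-6-hydroxy-3-methoxyphenyl]ethan-1-one F13.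
- A single methoxylation ortho to the phenoxide (NaOMe, CuBr, DMF, 110 °C) would give 4.

**Further compounds**

F1 | step 8 | benzyl 3,5-bis(benzyloxy)-4-methoxybenzoate | COc1c(OCc2ccccc2)cc(cc1OCc1ccccc1)C(=O)OCc1ccccc1
F2 | step 8 | 3,5-bis(benzyloxy)-4-methoxybenzoic acid | COc1c(OCc2ccccc2)cc(cc1OCc1ccccc1)C(O)=O
F3 | step 8 | 2-acetyl-3,5-bis(benzyloxy)-4,6-dimethoxyphenyl 3,5-bis(benzyloxy)-4-methoxybenzoate | CC(=O)c1c(OC(=O)c2cc(OCc3ccccc3)c(OC)c(OCc3ccccc3)c2)c(OC)c(OCc2ccccc2)c(OC)c1OCc1ccccc1
F4 | step 8 | 1-[2,4-bis(benzyloxy)-6-hydroxy-3,5-dimethoxyphenyl]-3-[3,5-bis(benzyloxy)-4-methoxyphenyl]propane-1,3-dione | COc1c(OCc2ccccc2)cc(cc1OCc1ccccc1)C(=O)CC(=O)c1c(O)c(OC)c(OCc2ccccc2)c(OC)c1OCc1ccccc1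
F5 | step 8 | 5,7-bis(benzyloxy)-2-[3,5-bis(benzyloxy)-4-methoxyphenyl]-6,8-dimethoxy-4H-chromen-4-one | COc1c(OCc2ccccc2)cc(cc1OCc1ccccc1)-c1cc(=O)c2c(OCc3ccccc3)c(OC)c(OCc3ccccc3)c(OC)c2o1
F6 | step 7 | 5,7-bis(benzyloxy)-6,8-dimethoxy-4-oxo-4H-chromene-2-carboxylic acid | OC(=O)c1cc(=O)c2c(OCc3ccccc3)c(OC)c(OCc3ccccc3)c(OC)c2o1
F7 | step 7 | 5,7-bis(benzyloxy)-6,8-dimethoxy-4-oxo-4H-chromene-2-carbonyl chloride | ClC(=O)c1cc(=O)c2c(OCc3ccccc3)c(OC)c(OCc3ccccc3)c(OC)c2o1
F8 | step 7 | 3-methoxy-2,4-bis(trimethylsilyloxy)penta-1,3-diene (geometry of the 3,4-double bond not controlled) | C=C(O[Si](C)(C)C)C(OC)=C(C)O[Si](C)(C)C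
F9 | step 7 | 1-[5,7-bis(benzyloxy)-6,8-dimethoxy-4-oxo-4H-chromen-2-yl]-4-methoxy-5-(trimethylsilyloxy)hex-4-ene-1,3-dione (alkene geometry not controlled) | COC(C(=O)CC(=O)c1cc(=O)c2c(OCc3ccccc3)c(OC)c(OCc3ccccc3)c(OC)c2o1)=C(C)O[Si](C)(C)C
F10 | step 3 | potassium 3-acetyl-2,6-bis(benzyloxy)-4-hydroxyphenyl sulfate | CC(=O)c1c(O)cc(OCc2ccccc2)c(OS(=O)(=O)[O-])c1OCc1ccccc1.[K+]
F11 | step 3 | 1-[2,4-bis(benzyloxy)-3,6-dihydroxyphenyl]ethan-1-one | CC(=O)c1c(O)cc(OCc2ccccc2)c(O)c1OCc1ccccc1
F12 | step 3 | 1-[2,4-bis(benzyloxy)-6-hydroxy-3-methoxyphenyl]ethan-1-one | CC(=O)c1c(O)cc(OCc2ccccc2)c(OC)c1OCc1ccccc1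
F13 | step 3 | 1-[2,4-bis(benzyloxy)-5-bromo-6-hydroxy-3-methoxyphenyl]ethan-1-one | CC(=O)c1c(O)c(Br)c(OCc2ccccc2)c(OC)c1OCc1ccccc1
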